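**Retrosynthetic overview**

1. The ring B quinone is unmasked last, by a phenol-selective oxidation of a 2′-hydroxy-5′-methoxy arene. Rings A and B carry the same four contiguous oxygens, so an electron-transfer oxidant such as (NH4)2Ce(NO3)6 could not be relied on to tell them apart; O2′ therefore travels as a MOM ether and is the only oxygen of ring B ever set free as a phenol.
2. The 7-OH is added to ring A by lithiation, borylation and oxidation at C7, the only C–H flanked by two methoxy groups (on C6 and C8).
3. Ring A and the pyran ring are made together. Ring A is para-dioxygenated (O1 on C8a para to the oxygen on C6, OMe on C8) and fused to the pyran, which is the pattern a Dötz benzannulation leaves: carbene carbon = C8a, its alkoxy group = the O1–C2–C3–C4 chain ending in the alkyne (C4a, C5), CO = C6, 1-methoxyvinyl = C8 and C7.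
4. The alkynol tether comes from Evans propargylation of the ring B arylacetyl imide, which sets C3 (S). Ring B is bought as 2,3,4-trimethoxybenzaldehyde.
5. Order of ring formation: ring B (purchased arene), then pyran ring and ring A in one step (step 11), then the quinone oxidation level of ring B (step 16).

Key step: step 11

Remark: chroman numbering is O1, C2, C3, C4, C4a, C5–C8, C8a; ring A is the benzo ring of the chroman and ring B the pendant arene or quinone (primed locants, C1′ bonded to C3). The single stereocentre C3 is S (C2 > ring B carbon > C4 > H).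

**Route**

Step 1
Reactants: 1 2,3,4-trimethoxybenzaldehyde
Product: 3 2,3,4-trimethoxyphenol, via 2,3,4-trimethoxyphenyl formate 2 (not isolated)
Conditions: mCPBA, CH2Cl2, 0 °C → rt; aq. NaHCO3 wash; then K2CO3 (cat.), MeOH, rt
Reagents that add atoms: meta-chloroperoxybenzoic acid, OOC(=O)c1cccc(Cl)c1
Why: Baeyer–Villiger (Dakin-type) oxidation, in which the electron-rich aryl group migrates to oxygen, followed by methanolysis of the aryl formate.

Step 2
Reactants: 3 2,3,4-trimethoxyphenol
Product: 4 1-(methoxymethoxy)-2,3,4-trimethoxybenzene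
Conditions: MOMCl, i-Pr2NEt, CH2Cl2, 0 °C → rt
Reagents that add atoms: chloromethyl methyl ether, COCCl
Why: O-alkylation of the phenol (Williamson type) installs an acetal that is stable to the bases, organolithiums and chromium chemistry ahead and is the only ring B oxygen group that can later be removed selectively.

Step 3
Reactants: 4 1-(methoxymethoxy)-2,3,4-trimethoxybenzene
Product: 6 1-bromo-2-(methoxymethoxy)-3,4,5-trimethoxybenzene, via aryllithium 5 (not isolated)
Conditions: n-BuLi, THF, 0 °C; then BrCH2CH2Br, −78 °C → rt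
Reagents that add atoms: 1,2-dibromoethane, BrCCBr
Why: Directed ortho-metalation, in which OMOM outranks OMe as director and has a single free ortho C–H, followed by bromine transfer from the dibromide, fixes the attachment carbon of ring B without regiochemical ambiguity.

Step 4
Reactants: 6 1-bromo-2-(methoxymethoxy)-3,4,5-trimethoxybenzene; 7 ethyl bromoacetate
Product: 9 ethyl 2-[2-(methoxymethoxy)-3,4,5-trimethoxyphenyl]acetate, via Reformatsky reagent 8 (not isolated)
Conditions: Zn dust, TMSCl (cat.), THF, 40 °C (7 to 8); then 6, Pd(dba)2 (2 mol %), XPhos (4 mol %), THF, 65 °C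
Reagents that add atoms: none
Why: Pd-catalysed α-arylation of a zinc ester enolate (Reformatsky–Negishi coupling): oxidative addition of zerovalent palladium into the aryl bromide, transmetalation and reductive elimination, with the weakly basic zinc enolate preventing double arylation.

Step 5
Reactants: 9 ethyl 2-[2-(methoxymethoxy)-3,4,5-trimethoxyphenyl]acetate
Product: 10 2-[2-(methoxymethoxy)-3,4,5-trimethoxyphenyl]acetic acid
Conditions: LiOH·H2O, THF/MeOH/H2O, rt; then 1 M HCl to pH 4, 0 °C
Reagents that add atoms: lithium hydroxide, [Li+].[OH-]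
Why: Saponification of the ethyl ester; the cold, mildly acidic work-up should leave the aryl MOM ether intact.

Step 6
Reactants: 10 2-[2-(methoxymethoxy)-3,4,5-trimethoxyphenyl]acetic acid; 11 (S)-4-benzyloxazolidin-2-one
Product: 13 (S)-4-benzyl-3-{2-[2-(methoxymethoxy)-3,4,5-trimethoxyphenyl]acetyl}oxazolidin-2-one, via mixed pivalic anhydride 12 (not isolated)
Conditions: t-BuCOCl, Et3N, THF, −20 °C; then 11, LiCl, −20 °C → rt
Reagents that add atoms: none
Why: N-acylation of the Evans auxiliary through the mixed anhydride, which is attacked at the less hindered arylacetyl carbonyl.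

Step 7
Reactants: 13 (S)-4-benzyl-3-{2-[2-(methoxymethoxy)-3,4,5-trimethoxyphenyl]acetyl}oxazolidin-2-one; 14 propargyl bromide
Product: 16 (S)-4-benzyl-3-{(S)-2-[2-(methoxymethoxy)-3,4,5-trimethoxyphenyl]pent-4-ynoyl}oxazolidin-2-one, via sodium Z-enolate 15 (not isolated)
Conditions: NaN(SiMe3)2 (1.05 equiv), THF, −78 °C; then 14 (3 equiv), −78 → −45 °C
Reagents that add atoms: none
Why: Evans asymmetric alkylation: the chelated Z-enolate is attacked by propargyl bromide on the face opposite the 4-benzyl group, which (aryl outranking propargyl) gives the 2S centre that becomes C3.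

Step 8
Reactants: 16 (S)-4-benzyl-3-{(S)-2-[2-(methoxymethoxy)-3,4,5-trimethoxyphenyl]pent-4-ynoyl}oxazolidin-2-one
Product: 17 (S)-2-[2-(methoxymethoxy)-3,4,5-trimethoxyphenyl]pent-4-yn-1-ol
Conditions: LiBH4, MeOH (1 equiv), THF, 0 °C
Reagents that add atoms: none
Why: Reductive cleavage of the imide at the exocyclic carbonyl gives the primary alcohol and returns the auxiliary; the conditions are non-basic enough to keep the benzylic stereocentre, and the alkyne is not reduced.

Step 9
Reactants: 18 methyl vinyl ether; 19 hexacarbonylchromium Cr(CO)6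
Product: 22 tetramethylammonium pentacarbonyl(2-methoxyacryloyl)chromate, via 1-methoxyvinyllithium 20 (not isolated), via lithium acylchromate 21 (not isolated)
Conditions: t-BuLi, THF, −78 → 0 °C; then Cr(CO)6, Et2O, 0 °C → rt; then Me4NBr, H2O
Reagents that add atoms: tetramethylammonium bromide, C[N+](C)(C)C.[Br-]
Why: Fischer carbene synthesis, first stage: the α-lithiated enol ether adds to a carbonyl ligand of zerovalent chromium, and cation exchange gives a storable acylmetalate salt.

Step 10
Reactants: 22 tetramethylammonium pentacarbonyl(2-methoxyacryloyl)chromate; 17 (S)-2-[2-(methoxymethoxy)-3,4,5-trimethoxyphenyl]pent-4-yn-1-ol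
Product: 24 pentacarbonyl{(1-methoxyvinyl)[(S)-2-(2-(methoxymethoxy)-3,4,5-trimethoxyphenyl)pent-4-yn-1-yloxy]carbene}chromium, via acetoxycarbene complex 23 (not isolated)
Conditions: AcBr, CH2Cl2, −40 °C; then 17, −40 → −10 °C; cold filtration through silica, used at once
Reagents that add atoms: none
Why: O-acylation of the acylmetalate gives a highly electrophilic acyloxycarbene, on which the primary alcohol exchanges by addition–elimination at the carbene carbon (alkoxy exchange on a Fischer carbene), well below the temperature at which the alkyne can react.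

Step 11
Reactants: 24 pentacarbonyl{(1-methoxyvinyl)[(S)-2-(2-(methoxymethoxy)-3,4,5-trimethoxyphenyl)pent-4-yn-1-yloxy]carbene}chromium
Product: 26 (S)-8-methoxy-3-[2-(methoxymethoxy)-3,4,5-trimethoxyphenyl]chroman-6-ol, via tricarbonylchromium arene complex 25 (not isolated)
Conditions: THF (0.01 M), argon, 50 °C; then air, rt
Reagents that add atoms: none
Why: Heating releases one CO cis to the carbene, the tethered alkyne coordinates and inserts into the Cr=C bond, and because only three atoms (C2, C3, C4) separate the carbene oxygen from the alkyne the internal alkyne carbon must bond to the carbene carbon (C8a–C4a), the reverse of the intermolecular preference; CO insertion (C5–C6) then gives an η4-dienylketene complex that electrocyclises onto the terminal carbon of the 1-methoxyvinyl group (C6–C7) and tautomerises to the phenol, which stays bound to Cr(CO)3 until air removes the metal. This is the Dötz benzannulation in its intramolecular form with the alkyne tethered through the carbene oxygen, and the closest known case is that of aryl(alkynyloxy)carbene chromium complexes, which give ring-fused hydroquinone monoethers. The pyran ring closes in the insertion event as a 6-exo-dig type closure onto the carbene carbon, and ring A closes by 6π electrocyclisation of the dienylketene. No stereocentre is formed; C3 sits in the tether, away from every reacting atom, and should be carried through unchanged. The step needs three selectivities: insertion regiochemistry, which the tether length secures; phenol formation over five-membered-ring or furan products, which alkenyl carbenes in THF favour; and ring closure over oligomerisation of the terminal alkyne, which high dilution secures.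

Step 12
Reactants: 26 (S)-8-methoxy-3-[2-(methoxymethoxy)-3,4,5-trimethoxyphenyl]chroman-6-ol
Product: 27 (S)-6,8-dimethoxy-3-[2-(methoxymethoxy)-3,4,5-trimethoxyphenyl]chroman
Conditions: MeI, K2CO3, acetone, 56 °C
Reagents that add atoms: iodomethane, CI
Why: Williamson methylation of the only free phenol; the MOM ether and the stereocentre are inert to carbonate.

Step 13
Reactants: 27 (S)-6,8-dimethoxy-3-[2-(methoxymethoxy)-3,4,5-trimethoxyphenyl]chroman
Product: 30 (S)-6,8-dimethoxy-3-[2-(methoxymethoxy)-3,4,5-trimethoxyphenyl]chroman-7-ol, via 7-lithiochroman 28 (not isolated), via dimethyl 7-boronate 29 (not isolated)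
Conditions: n-BuLi (1.2 equiv), THF, 0 °C → rt; then B(OMe)3, −78 °C → rt; then AcOH, 30% H2O2, 0 °C → rt
Reagents that add atoms: hydrogen peroxide, OO
Why: Directed ortho-metalation at C7, the one C–H that lies between two methoxy groups (the 2-position of a resorcinol diether; the MOM group of ring B has no free ortho C–H), then borylation and oxidative 1,2-shift from boron to oxygen.

Step 14
Reactants: 30 (S)-6,8-dimethoxy-3-[2-(methoxymethoxy)-3,4,5-trimethoxyphenyl]chroman-7-ol
Product: 31 {[(S)-6,8-dimethoxy-3-(2-(methoxymethoxy)-3,4,5-trimethoxyphenyl)chroman-7-yl]oxy}triisopropylsilane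
Conditions: TIPSCl, imidazole, DMAP (cat.), DMF, 40 °C
Reagents that add atoms: chlorotriisopropylsilane, CC(C)[Si](Cl)(C(C)C)C(C)C
Why: Silylation masks the ring A phenol, so that ring A holds no free OH during the oxidation, with a group that survives acid and leaves with buffered fluoride.

Step 15
Reactants: 31 {[(S)-6,8-dimethoxy-3-(2-(methoxymethoxy)-3,4,5-trimethoxyphenyl)chroman-7-yl]oxy}triisopropylsilane
Product: 32 6-[(S)-6,8-dimethoxy-7-(triisopropylsilyloxy)chroman-3-yl]-2,3,4-trimethoxyphenol
Conditions: HCl (3 M in MeOH), THF, 40 °C, argon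
Reagents that add atoms: none
Why: Acid-catalysed transacetalisation to methanol removes the aryl MOM ether; aryl methyl ethers, the chroman and the hindered aryl TIPS ether should be inert.

Step 16
Reactants: 32 6-[(S)-6,8-dimethoxy-7-(triisopropylsilyloxy)chroman-3-yl]-2,3,4-trimethoxyphenol
Product: 33 5-[(S)-6,8-dimethoxy-7-(triisopropylsilyloxy)chroman-3-yl]-2,3-dimethoxycyclohexa-2,5-diene-1,4-dione
Conditions: PhI(OAc)2 (1.1 equiv), MeCN/H2O (3:1), 0 °C
Reagents that add atoms: water, O
Why: Oxidative demethylation of a para-methoxyphenol by a hypervalent iodine reagent: ligand exchange at iodine is possible only at the free phenol O2′, water adds at C5′ and methanol leaves the quinone hemiketal, so ring A, which has no free phenol, is not touched.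

Step 17
Reactants: 33 5-[(S)-6,8-dimethoxy-7-(triisopropylsilyloxy)chroman-3-yl]-2,3-dimethoxycyclohexa-2,5-diene-1,4-dione
Product: 34 5-[(S)-7-hydroxy-6,8-dimethoxychroman-3-yl]-2,3-dimethoxycyclohexa-2,5-diene-1,4-dione (CNP0121136.1)
Conditions: Bu4NF, AcOH (1:1), THF, 0 °C
Reagents that add atoms: none
Why: Fluoride-induced desilylation of the aryl silyl ether, buffered with acetic acid so that the quinone and the C3–H next to it never meet a basic medium.

**Compound list**

1 | 2,3,4-trimethoxybenzaldehyde | COc1ccc(C=O)c(OC)c1OC | starting material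
2 | 2,3,4-trimethoxyphenyl formate | COc1ccc(OC=O)c(OC)c1OC | intermediate (not isolated)
3 | 2,3,4-trimethoxyphenol | COc1ccc(O)c(OC)c1OC | intermediate
4 | 1-(methoxymethoxy)-2,3,4-trimethoxybenzene | COCOc1ccc(OC)c(OC)c1OC | intermediate
5 | [2-(methoxymethoxy)-3,4,5-trimethoxyphenyl]lithium | COCOc1c([Li])cc(OC)c(OC)c1OC | intermediate (not isolated)
6 | 1-bromo-2-(methoxymethoxy)-3,4,5-trimethoxybenzene | COCOc1c(Br)cc(OC)c(OC)c1OC | intermediate
7 | ethyl bromoacetate | CCOC(=O)CBr | starting material
8 | bromo(2-ethoxy-2-oxoethyl)zinc | CCOC(=O)C[Zn]Br | intermediate (not isolated)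
9 | ethyl 2-[2-(methoxymethoxy)-3,4,5-trimethoxyphenyl]acetate | CCOC(=O)Cc1cc(OC)c(OC)c(OC)c1OCOC | intermediate
10 | 2-[2-(methoxymethoxy)-3,4,5-trimethoxyphenyl]acetic acid | OC(=O)Cc1cc(OC)c(OC)c(OC)c1OCOC | intermediate
11 | (S)-4-benzyloxazolidin-2-one | O=C1OC[C@H](Cc2ccccc2)N1 | starting material
12 | 2-[2-(methoxymethoxy)-3,4,5-trimethoxyphenyl]acetic pivalic anhydride | CC(C)(C)C(=O)OC(=O)Cc1cc(OC)c(OC)c(OC)c1OCOC | intermediate (not isolated)
13 | (S)-4-benzyl-3-{2-[2-(methoxymethoxy)-3,4,5-trimethoxyphenyl]acetyl}oxazolidin-2-one | COCOc1c(CC(=O)N2[C@@H](Cc3ccccc3)COC2=O)cc(OC)c(OC)c1OC | intermediate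
14 | propargyl bromide | C#CCBr | starting material
15 | sodium (Z)-enolate of 13 | COCOc1c(/C=C(\[O-])N2[C@@H](Cc3ccccc3)COC2=O)cc(OC)c(OC)c1OC.[Na+] | intermediate (not isolated)
16 | (S)-4-benzyl-3-{(S)-2-[2-(methoxymethoxy)-3,4,5-trimethoxyphenyl]pent-4-ynoyl}oxazolidin-2-one | C#CC[C@@H](c1cc(OC)c(OC)c(OC)c1OCOC)C(=O)N1[C@@H](Cc2ccccc2)COC1=O | intermediate
17 | (S)-2-[2-(methoxymethoxy)-3,4,5-trimethoxyphenyl]pent-4-yn-1-ol | C#CC[C@@H](c1cc(OC)c(OC)c(OC)c1OCOC)CO | intermediate
18 | methyl vinyl ether | COC=C | starting material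
19 | hexacarbonylchromium | O=C=[Cr](=C=O)(=C=O)(=C=O)(=C=O)=C=O | starting material
20 | 1-methoxyvinyllithium | COC([Li])=C | intermediate (not isolated)
21 | lithium pentacarbonyl(2-methoxyacryloyl)chromate | [Li+].COC(=C)C([O-])=[Cr](=C=O)(=C=O)(=C=O)(=C=O)=C=O | intermediate (not isolated)
22 | tetramethylammonium pentacarbonyl(2-methoxyacryloyl)chromate | C[N+](C)(C)C.COC(=C)C([O-])=[Cr](=C=O)(=C=O)(=C=O)(=C=O)=C=O | intermediate
23 | [acetoxy(1-methoxyvinyl)carbene]pentacarbonylchromium | CC(=O)OC(C(=C)OC)=[Cr](=C=O)(=C=O)(=C=O)(=C=O)=C=O | intermediate (not isolated)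
24 | pentacarbonyl{(1-methoxyvinyl)[(S)-2-(2-(methoxymethoxy)-3,4,5-trimethoxyphenyl)pent-4-yn-1-yloxy]carbene}chromium | COCOc1c([C@H](CC#C)COC(C(=C)OC)=[Cr](=C=O)(=C=O)(=C=O)(=C=O)=C=O)cc(OC)c(OC)c1OC | intermediate (key-step precursor)
25 | tricarbonyl(η6-arene)chromium complex of 26, chromium on ring A (metal fragment written apart in the SMILES) | COCOc1c([C@H]2COc3c(cc(O)cc3OC)C2)cc(OC)c(OC)c1OC.O=C=[Cr](=C=O)=C=O | intermediate (not isolated)
26 | (S)-8-methoxy-3-[2-(methoxymethoxy)-3,4,5-trimethoxyphenyl]chroman-6-ol | COCOc1c([C@H]2COc3c(cc(O)cc3OC)C2)cc(OC)c(OC)c1OC | intermediate (key-step product)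
27 | (S)-6,8-dimethoxy-3-[2-(methoxymethoxy)-3,4,5-trimethoxyphenyl]chroman | COCOc1c([C@H]2COc3c(cc(OC)cc3OC)C2)cc(OC)c(OC)c1OC | intermediate
28 | 7-lithio derivative of 27 | COCOc1c([C@H]2COc3c(cc(OC)c([Li])c3OC)C2)cc(OC)c(OC)c1OC | intermediate (not isolated)
29 | dimethyl {(S)-6,8-dimethoxy-3-[2-(methoxymethoxy)-3,4,5-trimethoxyphenyl]chroman-7-yl}boronate | COCOc1c([C@H]2COc3c(cc(OC)c(B(OC)OC)c3OC)C2)cc(OC)c(OC)c1OC | intermediate (not isolated)
30 | (S)-6,8-dimethoxy-3-[2-(methoxymethoxy)-3,4,5-trimethoxyphenyl]chroman-7-ol | COCOc1c([C@H]2COc3c(cc(OC)c(O)c3OC)C2)cc(OC)c(OC)c1OC | intermediate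
31 | {[(S)-6,8-dimethoxy-3-(2-(methoxymethoxy)-3,4,5-trimethoxyphenyl)chroman-7-yl]oxy}triisopropylsilane | COCOc1c([C@H]2COc3c(cc(OC)c(O[Si](C(C)C)(C(C)C)C(C)C)c3OC)C2)cc(OC)c(OC)c1OC | intermediate
32 | 6-[(S)-6,8-dimethoxy-7-(triisopropylsilyloxy)chroman-3-yl]-2,3,4-trimethoxyphenol | COc1cc([C@H]2COc3c(cc(OC)c(O[Si](C(C)C)(C(C)C)C(C)C)c3OC)C2)c(O)c(OC)c1OC | intermediate
33 | 5-[(S)-6,8-dimethoxy-7-(triisopropylsilyloxy)chroman-3-yl]-2,3-dimethoxycyclohexa-2,5-diene-1,4-dione | COC1=C(OC)C(=O)C([C@H]2COc3c(cc(OC)c(O[Si](C(C)C)(C(C)C)C(C)C)c3OC)C2)=CC1=O | intermediate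
34 | 5-[(S)-7-hydroxy-6,8-dimethoxychroman-3-yl]-2,3-dimethoxycyclohexa-2,5-diene-1,4-dione | COC1=C(OC)C(=O)C([C@H]2COc3c(cc(OC)c(O)c3OC)C2)=CC1=O | target

**Step count**

Total: 17 steps. Longest linear sequence: 16 steps (steps 1–8, then 10–17); step 9 is the one-step side branch to the acylchromate.

**Steps most likely to fail, with fallbacks**

Step 11 (key step). After CO loss, the terminal alkyne of a second molecule may insert faster than the tethered one and lead to oligomers, or the vinylketene may be diverted into cyclobutenone or furan formation instead of electrocyclising. The fallback buys ring A instead of building it and sets out from imide 13. Its sodium enolate 15 should be benzylated on the same face as in step 7 with 2-bromo-1-(bromomethyl)-3,5-dimethoxybenzene F1 (from commercial 3,5-dimethoxybenzyl bromide by ring bromination with NBS) to give the benzylated imide F2. LiBH4 in THF/MeOH should release the bromoaryl alcohol F3. An intramolecular Pd-catalysed aryl ether formation (Pd(OAc)2, t-BuXPhos, Cs2CO3, toluene, 80 °C; Buchwald–Hartwig etherification) then closes the pyran ring between the primary alcohol and the aryl bromide. This comes back to the route at 27, where step 13 takes over.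

Step 13. n-BuLi may metalate C6′–H of ring B or the benzylic C3–H, the latter opening the pyran by β-elimination of the O1 phenoxide or eroding the stereocentre, and the 2,6-dimethoxyaryl boronate may protodeboronate before it is oxidised. The fallback uses the chromium that the key step leaves on ring A and sets out from 24. The benzannulation is run under argon without the air work-up, and the phenol of complex 25 is methylated in the same flask (NaH, MeI, THF, 0 °C) to give the isolable tricarbonylchromium complex of ether 27, F4 (chromium on ring A). The Cr(CO)3 unit acidifies the C–H bonds of the complexed ring only, so n-BuLi at −78 °C should metalate ring A between its two methoxy groups and leave ring B alone, giving the 7-lithio complex F5. B(OMe)3 gives the 7-boronate complex F6, and AcOH/H2O2 oxidises the C–B bond and strips the metal in one operation. This comes back to the route at 30.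

Step 10. The acyloxycarbene may decompose before the β-branched alcohol captures it, or the alcohol may add in conjugate fashion to the methoxyvinyl group. The fallback makes the C2–O1 bond by alkylating the acylmetalate oxygen instead of exchanging at the carbene carbon, and sets out from alcohol 17. With Tf2O and 2,6-di-tert-butyl-4-methylpyridine in CH2Cl2 at −78 °C it should give the primary triflate F7, which is added cold to acylchromate 22 (CH2Cl2, −40 → 0 °C); keeping the triflate below 0 °C limits participation by the ortho oxygen of ring B. This comes back to the route at 24.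

**Further compounds**

F1 | step 11 | 2-bromo-1-(bromomethyl)-3,5-dimethoxybenzene | BrCc1cc(OC)cc(OC)c1Br
F2 | step 11 | (S)-4-benzyl-3-{(S)-3-(2-bromo-3,5-dimethoxyphenyl)-2-[2-(methoxymethoxy)-3,4,5-trimethoxyphenyl]propanoyl}oxazolidin-2-one | COc1cc(OC)c(Br)c(C[C@@H](c2cc(OC)c(OC)c(OC)c2OCOC)C(=O)N2[C@@H](Cc3ccccc3)COC2=O)c1
F3 | step 11 | (S)-3-(2-bromo-3,5-dimethoxyphenyl)-2-[2-(methoxymethoxy)-3,4,5-trimethoxyphenyl]propan-1-ol | COc1cc(OC)c(Br)c(C[C@@H](c2cc(OC)c(OC)c(OC)c2OCOC)CO)c1
F4 | step 13 | tricarbonyl(η6-arene)chromium complex of 27, chromium on ring A | COCOc1c([C@H]2COc3c(cc(OC)cc3OC)C2)cc(OC)c(OC)c1OC.O=C=[Cr](=C=O)=C=O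
F5 | step 13 | 7-lithio derivative of complex F4 | COCOc1c([C@H]2COc3c(cc(OC)c([Li])c3OC)C2)cc(OC)c(OC)c1OC.O=C=[Cr](=C=O)=C=O
F6 | step 13 | 7-(dimethoxyboryl) derivative of complex F4 | COCOc1c([C@H]2COc3c(cc(OC)c(B(OC)OC)c3OC)C2)cc(OC)c(OC)c1OC.O=C=[Cr](=C=O)=C=O
F7 | step 10 | (S)-2-[2-(methoxymethoxy)-3,4,5-trimethoxyphenyl]pent-4-yn-1-yl trifluoromethanesulfonate | C#CC[C@@H](c1cc(OC)c(OC)c(OC)c1OCOC)COS(=O)(=O)C(F)(F)F
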